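The summer run stopped short: from 3.00 min on it held about 5.3% of left-handed substrate beside 49.0% of right-handed substrate, an excess of 80.5%. It looks nearly the same as blue, at the same concentrations, but it carried 0.90 equiv of solid reagent against 1.20 equiv in blue. In summer the solid reagent was the limiting reagent, because its charge was less than the left-handed substrate charged, and the left-handed product ended at 89.0% of that substrate's charge. Blue and green carry a charge of solid reagent above their left-handed substrate, so for them I asked about time instead.

| flask | left-handed substrate | right-handed substrate | solid reagent | free catalyst | impurity | remark | time |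
|---|---|---|---|---|---|---|---|
| autumn | 0.0010 M | 0.0010 M | 0.60 equiv | 15 mol% | 23 µM | run made earlier |  |
| summer | 0.0010 M | 0.0010 M | 0.90 equiv | 15 mol% | 23 µM | run made earlier |  |
| dusk | 5.0 × 10⁻⁴ M | 5.0 × 10⁻⁴ M | 1.2 equiv | 15 mol% | 23 µM | run made earlier |  |
| green | 0.0010 M | 0.0010 M | 1.20 equiv | 15 mol% | 23 µM |  | 5.0 min |
| blue | 0.0010 M | 0.0010 M | 1.20 equiv | 15 mol% | 23 µM |  | 2.5 min |

| run | time / min | right-handed substrate / % | left-handed substrate / % | left-handed product / % |
|---|---|---|---|---|
| autumn | 0.417 | 50.1 | 38.6 | 10.5 |
| autumn | 1.33 | 48.1 | 18.6 | 30.0 |
| autumn | 2.50 | 51.1 | 20.6 | 29.3 |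
| autumn | 4.00 | 48.5 | 21.2 | 29.3 |
| autumn | 5.00 | 49.2 | 20.4 | 31.9 |
| summer | 1.00 | 50.8 | 24.0 | 26.6 |
| summer | 2.00 | 50.4 | 6.7 | 43.5 |
| summer | 3.00 | 49.1 | 4.6 | 42.9 |
| summer | 4.00 | 46.2 | 5.0 | 45.7 |
| summer | 5.00 | 49.0 | 5.3 | 44.5 |
| dusk | 1.00 | 50.3 | 14.7 | 38.7 |
| dusk | 2.00 | 49.5 | 1.9 | 49.2 |
| dusk | 3.00 | 49.6 | 1.2 | 49.9 |
| dusk | 4.00 | 47.0 | 0 | 48.9 |
| dusk | 5.00 | 46.7 | 0 | 50.3 |

(standard deviation of a reading: 1 percentage point)

- free catalyst is single-handed; left-handed substrate and right-handed substrate are mirror images of each other, charged as a racemate, each of them at the stated concentration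
- solid, in amounts per volume of the solution: solid reagent
- at the start none of the solid reagent is in solution
- an excess is the difference of the two amounts in percent of their sum
- an excess is below zero if the other one leads

1. which of the two ends with the higher excess of right-handed substrate over left-handed substrate among what is left of the two ("neither" if they lie within 2 percentage points) (green / blue / neither)
2. excess of right-handed substrate over left-handed substrate among what is left of the two at the end, green
3. excess of right-handed substrate over left-handed substrate among what is left of the two at the end, blue

I replaced the curve by its mean: the left-handed product made per minute from the start to the first reading, the mean feed rate, 0.532 mM min⁻¹ in summer. The autumn run, with less solid reagent, gave 0.504 mM min⁻¹. At the summer rate, I reckoned blue's left-handed substrate cleared in 1.88 min, earlier than its 2.5 min.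

The mean hides the tail, so I checked that error. At 2.00 min summer stood 1.70% above its later level, and I took this as blue's residue then. At the mean rate that residue would go in 0.0639 min. Decaying instead at the 2.05 min⁻¹ read from dusk, it would be 0.611% at blue's end, an excess of 97.5%. I therefore reckoned blue between that estimate and complete clearing, a range that lies mostly inside the margin of 2 percentage points from a green at full excess, and my own answer was neither.

The forecast differed in its choice: 100% for green, 97% for blue, hence green, holding that near the end of blue “that substrate should be nearly gone”.

The simulation gave 100% for green and 99.7% for blue, so neither.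

    partner + free catalyst + left-handed substrate → free catalyst + left-handed product (k = 5.81 × 10⁶ L² mol⁻² s⁻¹)
    partner + free catalyst + right-handed substrate → free catalyst + right-handed product (k = 35700 L² mol⁻² s⁻¹)
    free catalyst + impurity → spent catalyst (k = 37100 L mol⁻¹ s⁻¹)
    solid reagent ⇌ partner, rate k4*(cs4 - [partner]) while solid is left; crystals form when [partner] > cs4 (solubility = 0.360 mM, k = 0.0279 s⁻¹)

Take the neighbour flask like green but with 0.720 equiv of solid reagent. By the mean feed rate I reckoned that charge spent in 1.35 min, before the clearing reckoned at 1.88 min. I reckoned 14.0% of left-handed substrate remaining and an excess of 56.2%. At 5.00 min that flask held 14.4% of left-handed substrate, 0% of its solid reagent, and an excess of 55.1%.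

(The earlier runs and the new flask are simulated with made-up constants; noise was put on by code.)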